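**Plan**

- The target is two hexasubstituted phloroglucinol rings joined by one CH2. Ring A (butanoyl ring): C1 butanoyl, C2 OH, C3 CH3, C4 OH, C5 CH2 bridge, C6 OH. Ring B carries the propanoyl group.
- Retrosynthesis: first the five O-alkyl bonds and the C1–acyl bond of ring A are cut (ether cleavage, Friedel–Crafts). Ring A is then cut at C5–C6 and C3–C4, giving 3-ethoxy-2-methylcyclobutenone (C6, C1, C2, C3) and a methyl ynol ether (C4, C5) that already bears CH2–ring B.
- Further back: the propargylic C(sp3)–C(sp) bond (Stille), the benzylic C–Cl bond and the ring B acyl bond lead to 2,4,6-trimethoxytoluene.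
- Enabling feature: ring A is a benzene with oxygen on the alternate carbons C2, C4 and C6 and carbon on C1, C3 and C5. A 3-alkoxyvinylketene (oxygen at C6 and C2) and an alkoxyalkyne (oxygen at C4) deliver exactly this pattern when they combine to a phenol.
- Forward order: ring B is bought as an arene and fully dressed first. Ring A is the only ring built, in one thermal cascade beside the finished ring B. Butanoylation of its single free carbon and global dealkylation finish the route.
- Stereochemistry: the target has no stereocentre. The only stereogenic elements (a racemic quaternary carbon and one alkene geometry) are transient and vanish on aromatisation.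

Key step: step 6

Remark: the alkyne oxygen is carried as a methyl ether and the cyclobutenone oxygen as an ethyl ether. Both are removed at the end, so their identity is a protecting-group choice.

**Route**

Step 1
Reactants: 1 2,4,6-trimethoxytoluene
Product: 2 1-(2,4,6-trimethoxy-3-methylphenyl)propan-1-one
Conditions: EtCOCl, SnCl4, CH2Cl2, −10 to 0 °C
Reagents that add atoms: propanoyl chloride, CCC(=O)Cl
Why: Friedel–Crafts acylation, in which the two open positions of 1 are equivalent, the first ketone deactivates the ring against a second acylation, and SnCl4 at low temperature should leave the methoxy groups ortho to the new ketone intact.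

Step 2
Reactants: 2 1-(2,4,6-trimethoxy-3-methylphenyl)propan-1-one
Product: 3 1-[3-(chloromethyl)-2,4,6-trimethoxy-5-methylphenyl]propan-1-one
Conditions: (CH2O)n, HCl (g), ZnCl2 (cat.), 1,4-dioxane, 40 °C
Reagents that add atoms: formaldehyde (as paraformaldehyde), C=O; hydrogen chloride, Cl
Why: Blanc chloromethylation at the one remaining ring C–H, which is flanked by two methoxy groups and para to the third, while the ketone slows the ring enough to disfavour diarylmethane formation and HCl saturation keeps the benzylic position as the chloride.

Step 3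
Reactants: 4 2-chloro-1,1-dimethoxyethane
Product: 6 tributyl(methoxyethynyl)stannane, via lithium methoxyacetylide 5 (not isolated)
Conditions: LiNEt2 (3.1 equiv, from Et2NH and n-BuLi), THF, −78 to 0 °C; then Bu3SnCl, −78 °C to rt
Reagents that add atoms: tributyltin chloride, CCCC[Sn](Cl)(CCCC)CCCC
Why: base-induced double elimination (methanol, then HCl) of the chloroacetal followed by deprotonation gives acetylide 5, and stannylation with Bu3SnCl is the standard quench of an alkoxyacetylide.

Step 4
Reactants: 3 1-[3-(chloromethyl)-2,4,6-trimethoxy-5-methylphenyl]propan-1-one; 6 tributyl(methoxyethynyl)stannane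
Product: 7 1-[2,4,6-trimethoxy-3-(3-methoxyprop-2-yn-1-yl)-5-methylphenyl]propan-1-one
Conditions: Pd(PPh3)4 (5 mol %), THF, 60 °C
Reagents that add atoms: none
Why: Stille coupling, in which oxidative addition of the benzylic C–Cl bond to zerovalent palladium, transfer of the alkynyl group from tin and reductive elimination form the sp3–sp bond under neutral conditions that spare the ketone and the acid-sensitive ynol ether.

Step 5
Reactants: 8 1-ethoxyprop-1-yne
Product: 9 3-ethoxy-2-methylcyclobut-2-en-1-one
Conditions: AcCl (slow addition), Et3N, Et2O, 0 °C to rt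
Reagents that add atoms: acetyl chloride, CC(=O)Cl
Why: ketene–alkyne (2+2) cycloaddition, in which ketene made from acetyl chloride and Et3N is attacked at its carbonyl carbon by the methyl-bearing, oxygen-remote carbon of the ynol ether, placing methyl at C2 and ethoxy at C3 of the cyclobutenone.

Step 6
Reactants: 7 1-[2,4,6-trimethoxy-3-(3-methoxyprop-2-yn-1-yl)-5-methylphenyl]propan-1-one; 9 3-ethoxy-2-methylcyclobut-2-en-1-one
Product: 14 1-{3-[(4-ethoxy-6-hydroxy-2-methoxy-3-methylphenyl)methyl]-2,4,6-trimethoxy-5-methylphenyl}propan-1-one, via vinylketene 10 (not isolated), via vinylcyclobutenone 11 (not isolated), via dienylketene 12 (not isolated), via cyclohexadienone 13 (not isolated)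
Conditions: 9 (2.5 equiv), toluene, sealed tube, 120 °C then 150 °C; then K2CO3, MeOH, rt
Reagents that add atoms: none
Why: Proposed new method: heating should open 9 by four-electron electrocyclic ring opening to vinylketene 10, whose carbonyl carbon is attacked by the benzyl-bearing, oxygen-remote carbon of ynol ether 7 in a ketene–alkyne (2+2) cycloaddition to give 11, and 11 should open again to dienylketene 12. The closest known reaction is the Danheiser benzannulation of 3-alkyl- and 3-aryl-cyclobutenones with alkoxy- and siloxy-alkynes; a 3-alkoxycyclobutenone has not served as the ketene source, but the vinylcyclobutenone of every such annulation is itself a 3-alkoxycyclobutenone that opens thermally, which is the basis for expecting 9 to open at a somewhat higher temperature. Ring A then closes by thermally allowed disrotatory six-electron electrocyclisation of 12 (C6–C1 bond) to dienone 13, which enolises to the phenol. No stereocentre is created in 14: the quaternary carbon of 11 is racemic and is lost on ring opening, and the geometric isomer of 12 that cannot cyclise can return to 11. The selectivity needed is the regiochemistry of the (2+2) step, which the matched polarisation of the ynol ether (nucleophilic at the carbon remote from oxygen) and the ketene (electrophilic at the carbonyl carbon) secures so that C5–C6 and C3–C4 are the bonds formed. The methyl ynol ether has no β-hydrogen for retro-ene loss of an alkene at the temperature required, and the ring B ketone, flanked by two methoxy groups, should stay a spectator.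

Step 7
Reactants: 14 1-{3-[(4-ethoxy-6-hydroxy-2-methoxy-3-methylphenyl)methyl]-2,4,6-trimethoxy-5-methylphenyl}propan-1-one
Product: 15 1-{2-ethoxy-6-hydroxy-4-methoxy-3-methyl-5-[(2,4,6-trimethoxy-3-methyl-5-propanoylphenyl)methyl]phenyl}butan-1-one
Conditions: PrCOCl, TiCl4, CH2Cl2, −20 to 0 °C
Reagents that add atoms: butanoyl chloride, CCCC(=O)Cl
Why: Friedel–Crafts acylation directed by the titanium phenoxide, since C1 of ring A is the only aromatic C–H in the molecule and lies ortho to the free hydroxyl, ortho to the ethoxy group and para to the methoxy group, while ring B is fully substituted.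

Step 8
Reactants: 15 1-{2-ethoxy-6-hydroxy-4-methoxy-3-methyl-5-[(2,4,6-trimethoxy-3-methyl-5-propanoylphenyl)methyl]phenyl}butan-1-one
Product: 16 1-{2,4,6-trihydroxy-3-methyl-5-[(2,4,6-trihydroxy-3-methyl-5-propanoylphenyl)methyl]phenyl}butan-1-one
Conditions: BBr3 (10 equiv), CH2Cl2, −78 °C to rt; then H2O
Reagents that add atoms: none
Why: Lewis-acid ether cleavage, in which BBr3 coordinates each ether oxygen and bromide removes the methyl or ethyl group by SN2, the aryl ketones only chelate boron and return on aqueous work-up, and the low starting temperature limits acid-induced scission of the diarylmethane bridge.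

**Compound list**

1 | 2,4,6-trimethoxytoluene | Cc1c(OC)cc(OC)cc1OC | starting material
2 | 1-(2,4,6-trimethoxy-3-methylphenyl)propan-1-one | CCC(=O)c1c(OC)cc(OC)c(C)c1OC | intermediate
3 | 1-[3-(chloromethyl)-2,4,6-trimethoxy-5-methylphenyl]propan-1-one | CCC(=O)c1c(OC)c(CCl)c(OC)c(C)c1OC | intermediate
4 | 2-chloro-1,1-dimethoxyethane | COC(CCl)OC | starting material
5 | lithium methoxyacetylide | [Li]C#COC | intermediate (not isolated)
6 | tributyl(methoxyethynyl)stannane | CCCC[Sn](CCCC)(CCCC)C#COC | intermediate
7 | 1-[2,4,6-trimethoxy-3-(3-methoxyprop-2-yn-1-yl)-5-methylphenyl]propan-1-one | CCC(=O)c1c(OC)c(CC#COC)c(OC)c(C)c1OC | intermediate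
8 | 1-ethoxyprop-1-yne | CCOC#CC | starting material
9 | 3-ethoxy-2-methylcyclobut-2-en-1-one | CCOC1=C(C)C(=O)C1 | intermediate
10 | 3-ethoxy-2-methylbuta-1,3-dien-1-one (vinylketene) | CCOC(=C)C(C)=C=O | intermediate (not isolated)
11 | 4-(1-ethoxyethenyl)-3-methoxy-4-methyl-2-[(2,4,6-trimethoxy-3-methyl-5-propanoylphenyl)methyl]cyclobut-2-en-1-one (racemic vinylcyclobutenone) | CCOC(=C)C1(C)C(OC)=C(Cc2c(OC)c(C)c(OC)c(C(=O)CC)c2OC)C1=O | intermediate (not isolated)
12 | (3E)-5-ethoxy-3-methoxy-4-methyl-2-[(2,4,6-trimethoxy-3-methyl-5-propanoylphenyl)methyl]hexa-1,3,5-trien-1-one (dienylketene) | O=C=C(Cc1c(OC)c(C)c(OC)c(C(=O)CC)c1OC)/C(OC)=C(/C)C(=C)OCC | intermediate (not isolated)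
13 | 5-ethoxy-3-methoxy-4-methyl-2-[(2,4,6-trimethoxy-3-methyl-5-propanoylphenyl)methyl]cyclohexa-2,4-dien-1-one | CCOC1=C(C)C(OC)=C(Cc2c(OC)c(C)c(OC)c(C(=O)CC)c2OC)C(=O)C1 | intermediate (not isolated)
14 | 1-{3-[(4-ethoxy-6-hydroxy-2-methoxy-3-methylphenyl)methyl]-2,4,6-trimethoxy-5-methylphenyl}propan-1-one | CCOc1cc(O)c(Cc2c(OC)c(C)c(OC)c(C(=O)CC)c2OC)c(OC)c1C | intermediate
15 | 1-{2-ethoxy-6-hydroxy-4-methoxy-3-methyl-5-[(2,4,6-trimethoxy-3-methyl-5-propanoylphenyl)methyl]phenyl}butan-1-one | CCCC(=O)c1c(O)c(Cc2c(OC)c(C)c(OC)c(C(=O)CC)c2OC)c(OC)c(C)c1OCC | intermediate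
16 | 1-{2,4,6-trihydroxy-3-methyl-5-[(2,4,6-trihydroxy-3-methyl-5-propanoylphenyl)methyl]phenyl}butan-1-one | CCCC(=O)c1c(O)c(C)c(O)c(Cc2c(O)c(C)c(O)c(C(=O)CC)c2O)c1O | target

**Count**

Total steps: 8. Longest linear sequence: 6 steps (1, 2, 4, 6, 7, 8); the stannane (step 3) and the cyclobutenone (step 5) are one-step side branches.

**Steps most likely to fail**

Step 6 (proposed new method). The vinylogous-ester stabilisation of 9 may raise its ring-opening temperature to a point where ynol ether 7 oligomerises or the electron-rich phenol is consumed by excess ketene, or the cascade may stall at the vinylcyclobutenone stage. The fallback uses known chemistry and gives up the annulation. It sets out from chloride 3: Friedel–Crafts benzylation of an excess of arene 1 (ZnCl2 cat., CH2Cl2, 0 °C) should give the diarylmethane 1-{2,4,6-trimethoxy-3-methyl-5-[(2,4,6-trimethoxy-3-methylphenyl)methyl]phenyl}propan-1-one F1. Acylation of its single aromatic C–H with butanoyl chloride and SnCl4 should give 1-{2,4,6-trimethoxy-3-methyl-5-[(2,4,6-trimethoxy-3-methyl-5-propanoylphenyl)methyl]phenyl}butan-1-one F2. Cleavage of the six methyl ethers with BBr3 comes back to the route at target 16.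

Step 4. Slow transfer from tin to palladium may let the very ionisable trimethoxybenzyl chloride homocouple or solvolyse, and the ynol ether may hydrate during removal of tin residues. The fallback is a tin-free Negishi alkynylation. It sets out from chloride 3 and acetylide 5 (generated from 4 as in step 3): transmetalation of 5 with ZnBr2 should give bromo(methoxyethynyl)zinc F3, which is coupled with 3 under PdCl2(DPEphos) catalysis in THF at room temperature. The zinc acetylide does not add to the ketone. The fallback comes back at ynol ether 7.

Step 2. The product chloride may alkylate unreacted 2 (diarylmethane formation) or hydrolyse during isolation. The fallback installs the carbon at the aldehyde level. It sets out from ketone 2: Rieche formylation (Cl2CHOMe, TiCl4, CH2Cl2, 0 °C) should give 2,4,6-trimethoxy-3-methyl-5-propanoylbenzaldehyde F4. Reduction with NaBH4 in MeOH at −20 °C should touch only the aldehyde, the ketone between two methoxy groups being far slower, and give 1-[3-(hydroxymethyl)-2,4,6-trimethoxy-5-methylphenyl]propan-1-one F5. SOCl2 in CH2Cl2 at 0 °C comes back at chloride 3.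

**Further compounds**

F1 | step 6 | 1-{2,4,6-trimethoxy-3-methyl-5-[(2,4,6-trimethoxy-3-methylphenyl)methyl]phenyl}propan-1-one | CCC(=O)c1c(OC)c(Cc2c(OC)cc(OC)c(C)c2OC)c(OC)c(C)c1OC
F2 | step 6 | 1-{2,4,6-trimethoxy-3-methyl-5-[(2,4,6-trimethoxy-3-methyl-5-propanoylphenyl)methyl]phenyl}butan-1-one | CCCC(=O)c1c(OC)c(C)c(OC)c(Cc2c(OC)c(C)c(OC)c(C(=O)CC)c2OC)c1OC
F3 | step 4 | bromo(methoxyethynyl)zinc | COC#C[Zn]Br
F4 | step 2 | 2,4,6-trimethoxy-3-methyl-5-propanoylbenzaldehyde | CCC(=O)c1c(OC)c(C=O)c(OC)c(C)c1OC
F5 | step 2 | 1-[3-(hydroxymethyl)-2,4,6-trimethoxy-5-methylphenyl]propan-1-one | CCC(=O)c1c(OC)c(CO)c(OC)c(C)c1OC
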